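Compounds are numbered 1–28 as in the steps and the compound list. Guaiane numbering is used for the bicyclic compounds and as position labels in open-chain intermediates: C1 fusion carbinol, C2 methylene, C3 ketone, C4 (methyl C15), C5, C6 carbinol, C7 (side chain C11–C13), C8, C9 methylene, C10 (methyl C14). The α face is the face of the C10 methyl group.

## Analysis of the target

The target 28 is a guaiane: a cyclopentenone (C1–C5) fused through C1 and C5 to a cycloheptane (C1, C5–C10). It has five stereocentres, (1R,6R,7S,8R,10S). The C6 hydroxyl, the C7 side chain, the C8 angelate and the C10 methyl lie on the α face, and the C1 hydroxyl lies on the β face. C6, C7 and C8 are therefore contiguous and all-cis, and H-10 is cis to the C1 oxygen. The sensitive groups are the angelate (Z to E isomerisation), the tertiary acetate on C11 (1,3-related to O6 and O8, so open to acyl migration) and the β-hydroxy enone (retro-aldol opening at C1–C2, elimination). The difficulty is a seven-membered ring with four stereocentres, in which C7 is wedged between two oxygenated carbons and the quaternary C11, next to a fully substituted carbinol at the ring fusion. The strategy rests on C9, the only unfunctionalised ring methylene. Its neighbours are C8, whose oxygen can be carried as an acyl group, and C10, whose methyl group and quaternary neighbour C1 make C10–C9 an isopropenyl group on C1. A C8 acyl radical adding to the terminus of that group closes the ring.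

## Retrosynthetic reasoning

**Silyl ethers (28 from 27).** The two free hydroxyls are masked as triethylsilyl ethers. Both come off in one buffered fluoride step at the very end, so the β-hydroxy enone never meets base.

**C8–O acyl bond (27 from 24 and 25).** The angelate is cut off next, because the Z-enoate should be exposed to as few steps as possible. The forward esterification has to acylate a hindered secondary alcohol without Z to E isomerisation and without moving the neighbouring acetate.

**C8 carbinol (24 from 23).** The C8 alcohol is taken back to a ketone, which is what an acyl radical cyclisation delivers. The forward reduction has to spare the C3 enone and bring hydride to the β face, so that O8 ends cis to the C7 side chain.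

**C8–C9 bond (23 from 22).** Cutting at C9 removes the seven-membered ring in one stroke and leaves C1, C6 and C7 to be set in an open chain. Every other ring bond carries a heteroatom or a stereocentre on both ends. The forward reaction has to close 7-endo onto the isopropenyl terminus faster than the acyl radical is lost, and has to deliver hydrogen to C10 cis to O1.

**Functional-group order (22 from 21, 19, 18, 17).** The selenoester is the most reactive group and is made last, from acid 21. The acid comes from imide 19 by removal of the auxiliary. The tertiary C11 hydroxyl is acetylated while it is the only free hydroxyl (18 to 19), which requires the secondary C6 hydroxyl to be silylated first (17 to 18).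

**C6–C7 bond (17 from 10 and 15; 15 from 11 and 12).** This cut creates C6 and C7 together. The cis relation of O6 and C11 on the ring corresponds to an anti aldol in the chain C8–C7–C6–C5, so an anti-selective aldol under control of auxiliary 12 is needed. Because the enolate is chiral and aldehyde 10 is racemic at C1, the same step also separates the two C1 series as diastereomers. The acyl component 15 comes from acid 11 and auxiliary 12.

**C5–C6 bond (10 from 9; 9 from 5 and 6).** The formyl carbon is attached to C5 by addition of the masked formyl anion from 6 to the C5 carbonyl of vinylogous silyl ester 5, with transposition of the enone. A C5 enol sulfonate and cross-coupling were not used: making it would require organometallic addition to an enedione whose C2 methylene is flanked by two carbonyls and would be deprotonated instead.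

**C1–C10 bond (5 from 4; 4 from 1 and 2).** The isopropenyl carbinol comes from addition of 2 to the C1 carbonyl of trione 1. In the enolate of 1 the other two carbonyls are tied up as a vinylogous carboxylate, so C1 is the only ketone left. Silylation of 4 then fixes the enol ether at O3, away from the quaternary centre, which is the regiochemistry the transposition needs.

## Alternatives that were turned down

**Alternative 1:** This cuts C1–C5 and C7–C8 together. Forward, a silyl Lewis acid opens a C7–C11 epoxide of an enol silane to a siloxyallyl cation, which adds (4+3) across a tethered furan and gives the oxygen-bridged hydroazulenone A1.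
- For: both rings, the C1–O bond, C7 with its C11 oxygen and the C10 methyl carbon arrive in one step. In ring construction it is stronger than the chosen route.
- Against: the furan oxygen bridges C1 and C8 on the same face, whereas 28 has O1 and O8 on opposite faces. One C–O bond must therefore be broken and the oxygen reinstalled with inversion. A1 also still needs reduction of the C6 ketone, facial hydrogenation of C9=C10, unmasking of C3 and desaturation to C4=C5.
- Comparison: the chosen route builds one ring bond instead of two, but 23 is one reduction and two group operations from 28, with every oxygen already in place and correctly configured.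

**Alternative 2:** This cuts C3–C4 and C1–C5 of the five-membered ring. Forward, Lewis-acid ionisation of an acetal starts a Prins cyclisation, and a pinacol shift enlarges a cyclohexanol to the cis-fused hydroazulenone A2.
- For: this is a well-behaved cationic cascade that sets the fusion carbinol and the C10 methyl with predictable relative configuration. On reliability of the ring-forming event it is at least as strong as a radical 7-endo closure.
- Against: A2 lacks the C7 side chain and the C4=C5 unsaturation. C7 would have to be functionalised late through an enolate that has the C8 oxygen in the β position, the C5 stereocentre is made only to be destroyed, and a tertiary benzyl ether on C1 must be removed beside an enone.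
- Comparison: the chosen route pays with a less certain key step, but brings C6, C7 and C11 in before ring closure by one aldol and needs far fewer steps after the rings exist.

**Alternative 3:** This cuts C1–C2 as the last skeletal bond. Forward, anodic oxidation of a tetrasubstituted furan in an alcohol solvent, hydrolysis to the cis-enedione and aldol closure give A3, the 6-O-silyl ether of 28.
- For: the fragile hydroxy-cyclopentenone is unveiled last from a robust furan, and only a desilylation follows. On end-game economy it matches or beats the chosen route.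
- Against: the furan precursor already contains the complete seven-membered ring with C6, C7, C8 and C10 set, so the main problem is postponed, not solved. In the enedione C10 is α to the C1 ketone and can epimerise before the aldol, the facial sense of that aldol at C1 is uncontrolled, and the aqueous acid and base meet the angelate and the migratable acetate.
- Comparison: the chosen route meets the seven-membered ring head-on and fixes C1 before any base-sensitive ester is present.

Key step: step 12

Assumption on the chemistry: trione 1 reacts as its enol (2-hydroxy-3-methylcyclopent-2-ene-1,4-dione). C1 is carried racemic from step 1 to step 7, where the oxazolidinone separates the two C1 series as diastereomers, so half of aldehyde 10 is lost there.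

## Steps

Step 1
Reactants: 1 3-methylcyclopentane-1,2,4-trione; 2 isopropenylmagnesium bromide
Product: 4 rac-3,5-dihydroxy-2-methyl-5-(prop-1-en-2-yl)cyclopent-2-en-1-one, via the bromomagnesium enolate 3 (not isolated)
Conditions: 2 (2.5 equiv), LaCl3·2LiCl (0.3 equiv), THF, −78 → 0 °C; aq. NH4Cl, pH 3
Reagents that add atoms: none
Why: Grignard addition to a ketone; the first equivalent only deprotonates the acidic enol, which turns the C3/C5 carbonyl pair into an unreactive vinylogous carboxylate and leaves C1 as the single ketone, the carbonyl of this trione that also reacts selectively with nitrogen nucleophiles and hydride. Adding to the enolate avoids an enedione intermediate whose C2 methylene would be deprotonated; C1 is formed racemic.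

Step 2
Reactants: 4 rac-3,5-dihydroxy-2-methyl-5-(prop-1-en-2-yl)cyclopent-2-en-1-one
Product: 5 rac-2-methyl-5-(prop-1-en-2-yl)-3,5-bis(triethylsilyloxy)cyclopent-2-en-1-one
Conditions: TESOTf (2.4 equiv), 2,6-lutidine, CH2Cl2, −78 → 0 °C
Reagents that add atoms: triethylsilyl trifluoromethanesulfonate, CC[Si](CC)(CC)OS(=O)(=O)C(F)(F)F
Why: Silyl triflate silylation; the enol oxygen on C3, next to the ring methylene, is silylated in preference to the oxygen on C5, which is screened by the quaternary C1, and the second equivalent caps the tertiary hydroxyl. This fixes the vinylogous silyl ester with its carbonyl at C5.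

Step 3
Reactants: 5 rac-2-methyl-5-(prop-1-en-2-yl)-3,5-bis(triethylsilyloxy)cyclopent-2-en-1-one; 6 1,3-dithiane
Product: 9 rac-3-(1,3-dithian-2-yl)-2-methyl-4-(prop-1-en-2-yl)-4-(triethylsilyloxy)cyclopent-2-en-1-one, via 2-lithio-1,3-dithiane 7 (not isolated), via the tertiary carbinol adduct 8 (not isolated)
Conditions: 6, n-BuLi, THF, −30 °C; then 5, −78 → −20 °C; then 1 M HCl, THF, 0 °C
Reagents that add atoms: none
Why: Stork–Danheiser transposition; the sulfur-stabilised carbanion adds 1,2 to the only carbonyl (C5), and cold acid hydrolyses the silyl enol ether and expels the C5 hydroxyl, which moves the enone to C3/C4=C5 and leaves the masked formyl carbon C6 on C5. The tertiary silyl ether on C1 should survive the brief acid treatment.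

Step 4
Reactants: 9 rac-3-(1,3-dithian-2-yl)-2-methyl-4-(prop-1-en-2-yl)-4-(triethylsilyloxy)cyclopent-2-en-1-one
Product: 10 rac-2-methyl-3-oxo-5-(prop-1-en-2-yl)-5-(triethylsilyloxy)cyclopent-1-ene-1-carbaldehyde
Conditions: PhI(O2CCF3)2, NaHCO3, MeCN–H2O (9:1), 0 °C
Reagents that add atoms: water, O
Why: Oxidative dithioacetal hydrolysis with a hypervalent iodine reagent; sulfur is oxidised much faster than the isopropenyl group or the electron-poor enone, and the bicarbonate buffer protects the silyl ether.

Step 5
Reactants: 11 3-hydroxy-3-methylbutanoic acid; 12 (4R)-4-benzyl-1,3-oxazolidin-2-one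
Product: 14 (4R)-4-benzyl-3-(3-hydroxy-3-methylbutanoyl)-1,3-oxazolidin-2-one, via the mixed pivalic anhydride 13 (not isolated)
Conditions: Et3N, pivaloyl chloride, THF, −20 °C; then LiCl, 12, −20 → 23 °C
Reagents that add atoms: none
Why: N-Acylation of an oxazolidinone through a mixed anhydride with LiCl/Et3N activation; the tertiary hydroxyl is too hindered to be acylated under these conditions.

Step 6
Reactants: 14 (4R)-4-benzyl-3-(3-hydroxy-3-methylbutanoyl)-1,3-oxazolidin-2-one
Product: 15 (4R)-4-benzyl-3-[3-methyl-3-(trimethylsilyloxy)butanoyl]-1,3-oxazolidin-2-one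
Conditions: TMSCl, imidazole, DMF, 23 °C
Reagents that add atoms: chlorotrimethylsilane, C[Si](C)(C)Cl
Why: Silylation of the tertiary alcohol; the trimethylsilyl ether blocks retro-aldol loss of the C11 unit during enolisation and can later be removed without touching the triethylsilyl ether on C1.

Step 7
Reactants: 10 rac-2-methyl-3-oxo-5-(prop-1-en-2-yl)-5-(triethylsilyloxy)cyclopent-1-ene-1-carbaldehyde; 15 (4R)-4-benzyl-3-[3-methyl-3-(trimethylsilyloxy)butanoyl]-1,3-oxazolidin-2-one
Product: 17 (4R)-4-benzyl-3-{(2R,3R)-3-hydroxy-2-(2-hydroxypropan-2-yl)-3-[(5R)-2-methyl-3-oxo-5-(prop-1-en-2-yl)-5-(triethylsilyloxy)cyclopent-1-en-1-yl]propanoyl}-1,3-oxazolidin-2-one, via the bis(trimethylsilyl) ether 16 (not isolated)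
Conditions: 15 (1.1 equiv), MgCl2 (0.3 equiv), Et3N, TMSCl, EtOAc, 23 °C; then citric acid, MeOH, 0 °C; chromatography
Reagents that add atoms: none
Why: MgCl2-catalysed anti-selective aldol reaction of an N-acyloxazolidinone (soft enolisation, silyl trapping of the aldolate); the chelated Z-enolate is attacked on the face away from the benzyl group, which sets C7, and the boat-like transition state puts the C6 oxygen anti to the C7 substituent, which sets C6, both under reagent control. Each enantiomer of 10 should thus give one diastereomer, and 17 (from the 5R aldehyde) is separated from its C1 epimer after the mild methanolysis that removes both trimethylsilyl groups but not the triethylsilyl group.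

Step 8
Reactants: 17 (4R)-4-benzyl-3-{(2R,3R)-3-hydroxy-2-(2-hydroxypropan-2-yl)-3-[(5R)-2-methyl-3-oxo-5-(prop-1-en-2-yl)-5-(triethylsilyloxy)cyclopent-1-en-1-yl]propanoyl}-1,3-oxazolidin-2-one
Product: 18 (4R)-4-benzyl-3-{(2R,3R)-2-(2-hydroxypropan-2-yl)-3-[(5R)-2-methyl-3-oxo-5-(prop-1-en-2-yl)-5-(triethylsilyloxy)cyclopent-1-en-1-yl]-3-(triethylsilyloxy)propanoyl}-1,3-oxazolidin-2-one
Conditions: TESCl, imidazole, DMAP (cat.), DMF, 0 → 23 °C
Reagents that add atoms: chlorotriethylsilane, CC[Si](Cl)(CC)CC
Why: Chlorosilane/imidazole silylation is selective for the secondary C6 hydroxyl; the tertiary C11 hydroxyl would need a silyl triflate and stays free. A triethylsilyl group is chosen here so that both silyl ethers leave together in the last step.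

Step 9
Reactants: 18 (4R)-4-benzyl-3-{(2R,3R)-2-(2-hydroxypropan-2-yl)-3-[(5R)-2-methyl-3-oxo-5-(prop-1-en-2-yl)-5-(triethylsilyloxy)cyclopent-1-en-1-yl]-3-(triethylsilyloxy)propanoyl}-1,3-oxazolidin-2-one
Product: 19 (4R)-4-benzyl-3-{(2R,3R)-2-(2-acetoxypropan-2-yl)-3-[(5R)-2-methyl-3-oxo-5-(prop-1-en-2-yl)-5-(triethylsilyloxy)cyclopent-1-en-1-yl]-3-(triethylsilyloxy)propanoyl}-1,3-oxazolidin-2-one
Conditions: Ac2O, DMAP, Et3N, CH2Cl2, 23 → 40 °C
Reagents that add atoms: acetic anhydride, CC(=O)OC(C)=O
Why: DMAP-catalysed acetylation of the only free hydroxyl, the tertiary C11 alcohol; triethylamine does not enolise the hindered imide, so C7 is not at risk.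

Step 10
Reactants: 19 (4R)-4-benzyl-3-{(2R,3R)-2-(2-acetoxypropan-2-yl)-3-[(5R)-2-methyl-3-oxo-5-(prop-1-en-2-yl)-5-(triethylsilyloxy)cyclopent-1-en-1-yl]-3-(triethylsilyloxy)propanoyl}-1,3-oxazolidin-2-one
Product: 21 (2R,3R)-2-(2-acetoxypropan-2-yl)-3-[(5R)-2-methyl-3-oxo-5-(prop-1-en-2-yl)-5-(triethylsilyloxy)cyclopent-1-en-1-yl]-3-(triethylsilyloxy)propanoic acid, via the peroxy acid 20 (not isolated)
Conditions: LiOH, H2O2, THF–H2O (3:1), 0 °C; then aq. Na2SO3; 1 M HCl to pH 3
Reagents that add atoms: hydrogen peroxide, OO
Why: Hydroperoxide cleavage of an N-acyloxazolidinone at the exocyclic carbonyl; the weakly basic hydroperoxide anion should spare the tertiary acetate, and Weitz–Scheffer epoxidation of the enone is blocked because C5 is tetrasubstituted and flanked by C1 and C6. Sulfite reduces the peroxy acid to the acid.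

Step 11
Reactants: 21 (2R,3R)-2-(2-acetoxypropan-2-yl)-3-[(5R)-2-methyl-3-oxo-5-(prop-1-en-2-yl)-5-(triethylsilyloxy)cyclopent-1-en-1-yl]-3-(triethylsilyloxy)propanoic acid
Product: 22 Se-phenyl (2R,3R)-2-(2-acetoxypropan-2-yl)-3-[(5R)-2-methyl-3-oxo-5-(prop-1-en-2-yl)-5-(triethylsilyloxy)cyclopent-1-en-1-yl]-3-(triethylsilyloxy)propaneselenoate
Conditions: PhSeSePh, Bu3P, CH2Cl2, 23 °C
Reagents that add atoms: diphenyl diselenide, c1ccc(cc1)[Se][Se]c1ccccc1
Why: Phosphine/diselenide conversion of a carboxylic acid into its Se-phenyl selenoester through the acyloxyphosphonium ion; the neutral medium avoids β-elimination of the acetate or silyloxy group across C7.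

Step 12
Reactants: 22 Se-phenyl (2R,3R)-2-(2-acetoxypropan-2-yl)-3-[(5R)-2-methyl-3-oxo-5-(prop-1-en-2-yl)-5-(triethylsilyloxy)cyclopent-1-en-1-yl]-3-(triethylsilyloxy)propaneselenoate
Product: 23 (1R,6R,7R,10S)-11-acetoxy-1,6-bis(triethylsilyloxy)guai-4-ene-3,8-dione
Conditions: Bu3SnH (syringe pump), AIBN (cat.), benzene (0.005 M), 80 °C
Reagents that add atoms: none
Why: The tributyltin radical abstracts the phenylseleno group of 22 and gives the C8 acyl radical. This nucleophilic radical adds to C9, the unsubstituted terminus of the isopropenyl group on C1, and forms the C8–C9 bond; the closest known reaction type is the 7-endo cyclisation of acyl radicals from Se-phenyl selenoesters onto 1,1-disubstituted alkenes. The seven-membered ring closes in the 7-endo-trig mode, because 6-exo attack at the disubstituted C10 is sterically slower and would give a primary radical, and attack on the C4=C5 bond would need a 5-endo or 4-exo closure. C6 and C1 sit geminal on the cyclopentene double bond, which holds the acyl carbon near the alkene and should let ring closure outrun loss of CO and direct reduction, helped by the low stannane concentration. The tertiary C10 radical then takes hydrogen from Bu3SnH and carries the chain. C10 is the one new stereocentre: the α face of the new ring carries the C6 silyloxy group and the bulky C7 side chain, so the stannane should approach from the β face, next to the C1 oxygen, which places H-10 cis to that oxygen and the methyl group α. C1, C6 and C7 are not touched, and the neutral conditions protect the β-acetoxy, β-silyloxy ketone from elimination.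

Step 13
Reactants: 23 (1R,6R,7R,10S)-11-acetoxy-1,6-bis(triethylsilyloxy)guai-4-ene-3,8-dione
Product: 24 (1R,6R,7R,8R,10S)-11-acetoxy-8-hydroxy-1,6-bis(triethylsilyloxy)guai-4-en-3-one
Conditions: NaBH4, MeOH–CH2Cl2 (1:1), −78 → −40 °C; AcOH
Reagents that add atoms: none
Why: Low-temperature borohydride reduction is selective for the saturated C8 ketone over the conjugated, tetrasubstituted C3 enone. Hydride should arrive on the β face, away from the α groups on C6, C7 and C10, and give the 8α alcohol cis to the C7 side chain; the cold acidic quench limits acetyl migration from O11 to O8.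

Step 14
Reactants: 24 (1R,6R,7R,8R,10S)-11-acetoxy-8-hydroxy-1,6-bis(triethylsilyloxy)guai-4-en-3-one; 25 angelic acid
Product: 27 (1R,6R,7R,8R,10S)-11-acetoxy-3-oxo-1,6-bis(triethylsilyloxy)guai-4-en-8-yl (Z)-2-methylbut-2-enoate, via the mixed trichlorobenzoic anhydride 26 (not isolated)
Conditions: 25, 2,4,6-trichlorobenzoyl chloride, Et3N, toluene, 23 °C; then 24, 80 °C
Reagents that add atoms: none
Why: Yamaguchi esterification through the mixed anhydride without added DMAP, the usual way to put an angeloyl group on a hindered secondary alcohol without Z to E isomerisation; the tertiary acetate and the silyl ethers are inert.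

Step 15
Reactants: 27 (1R,6R,7R,8R,10S)-11-acetoxy-3-oxo-1,6-bis(triethylsilyloxy)guai-4-en-8-yl (Z)-2-methylbut-2-enoate
Product: 28 (1R,6R,7S,8R,10S)-11-acetoxy-1,6-dihydroxy-3-oxoguai-4-en-8-yl (Z)-2-methylbut-2-enoate
Conditions: HF·pyridine, pyridine, THF, 0 → 23 °C
Reagents that add atoms: none
Why: Fluoride cleavage of both triethylsilyl ethers under buffered, non-basic conditions, which avoid retro-aldol opening at C1–C2 and acyl migration among O6, O8 and O11.

## Compound list

1 | 3-methylcyclopentane-1,2,4-trione | CC1C(=O)CC(=O)C1=O | starting material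
2 | isopropenylmagnesium bromide | CC(=C)[Mg]Br | starting material
3 | bromomagnesium 2-methyl-3,5-dioxocyclopent-1-en-1-olate (not isolated) | CC1=C(O[Mg]Br)C(=O)CC1=O | intermediate
4 | rac-3,5-dihydroxy-2-methyl-5-(prop-1-en-2-yl)cyclopent-2-en-1-one | CC1=C(O)CC(O)(C(C)=C)C1=O | intermediate
5 | rac-2-methyl-5-(prop-1-en-2-yl)-3,5-bis(triethylsilyloxy)cyclopent-2-en-1-one | CC1=C(O[Si](CC)(CC)CC)CC(O[Si](CC)(CC)CC)(C(C)=C)C1=O | intermediate
6 | 1,3-dithiane | C1CSCSC1 | starting material
7 | 2-lithio-1,3-dithiane (not isolated) | [Li]C1SCCCS1 | intermediate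
8 | rac-1-(1,3-dithian-2-yl)-2-methyl-5-(prop-1-en-2-yl)-3,5-bis(triethylsilyloxy)cyclopent-2-en-1-ol, diastereomer mixture (not isolated) | CC1=C(O[Si](CC)(CC)CC)CC(O[Si](CC)(CC)CC)(C(C)=C)C1(O)C2SCCCS2 | intermediate
9 | rac-3-(1,3-dithian-2-yl)-2-methyl-4-(prop-1-en-2-yl)-4-(triethylsilyloxy)cyclopent-2-en-1-one | CC1=C(C2SCCCS2)C(O[Si](CC)(CC)CC)(C(C)=C)CC1=O | intermediate
10 | rac-2-methyl-3-oxo-5-(prop-1-en-2-yl)-5-(triethylsilyloxy)cyclopent-1-ene-1-carbaldehyde | CC1=C(C=O)C(O[Si](CC)(CC)CC)(C(C)=C)CC1=O | intermediate
11 | 3-hydroxy-3-methylbutanoic acid | CC(C)(O)CC(=O)O | starting material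
12 | (4R)-4-benzyl-1,3-oxazolidin-2-one | O=C1N[C@H](Cc2ccccc2)CO1 | starting material
13 | 3-hydroxy-3-methylbutanoic pivalic anhydride (not isolated) | CC(C)(O)CC(=O)OC(=O)C(C)(C)C | intermediate
14 | (4R)-4-benzyl-3-(3-hydroxy-3-methylbutanoyl)-1,3-oxazolidin-2-one | CC(C)(O)CC(=O)N1[C@H](Cc2ccccc2)COC1=O | intermediate
15 | (4R)-4-benzyl-3-[3-methyl-3-(trimethylsilyloxy)butanoyl]-1,3-oxazolidin-2-one | CC(C)(O[Si](C)(C)C)CC(=O)N1[C@H](Cc2ccccc2)COC1=O | intermediate
16 | bis(trimethylsilyl) ether of 17 at O6 and O11 (not isolated) | O=C([C@@H](C(C)(C)O[Si](C)(C)C)[C@@H](O[Si](C)(C)C)C1=C(C)C(=O)C[C@@]1(O[Si](CC)(CC)CC)C(C)=C)N3[C@H](Cc4ccccc4)COC3=O | intermediate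
17 | (4R)-4-benzyl-3-{(2R,3R)-3-hydroxy-2-(2-hydroxypropan-2-yl)-3-[(5R)-2-methyl-3-oxo-5-(prop-1-en-2-yl)-5-(triethylsilyloxy)cyclopent-1-en-1-yl]propanoyl}-1,3-oxazolidin-2-one | O=C([C@@H](C(C)(C)O)[C@@H](O)C1=C(C)C(=O)C[C@@]1(O[Si](CC)(CC)CC)C(C)=C)N3[C@H](Cc4ccccc4)COC3=O | intermediate
18 | (4R)-4-benzyl-3-{(2R,3R)-2-(2-hydroxypropan-2-yl)-3-[(5R)-2-methyl-3-oxo-5-(prop-1-en-2-yl)-5-(triethylsilyloxy)cyclopent-1-en-1-yl]-3-(triethylsilyloxy)propanoyl}-1,3-oxazolidin-2-one | O=C([C@@H](C(C)(C)O)[C@@H](O[Si](CC)(CC)CC)C1=C(C)C(=O)C[C@@]1(O[Si](CC)(CC)CC)C(C)=C)N3[C@H](Cc4ccccc4)COC3=O | intermediate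
19 | (4R)-4-benzyl-3-{(2R,3R)-2-(2-acetoxypropan-2-yl)-3-[(5R)-2-methyl-3-oxo-5-(prop-1-en-2-yl)-5-(triethylsilyloxy)cyclopent-1-en-1-yl]-3-(triethylsilyloxy)propanoyl}-1,3-oxazolidin-2-one | O=C([C@@H](C(C)(C)OC(C)=O)[C@@H](O[Si](CC)(CC)CC)C1=C(C)C(=O)C[C@@]1(O[Si](CC)(CC)CC)C(C)=C)N3[C@H](Cc4ccccc4)COC3=O | intermediate
20 | peroxy acid of 21 (not isolated) | OOC(=O)[C@@H](C(C)(C)OC(C)=O)[C@@H](O[Si](CC)(CC)CC)C1=C(C)C(=O)C[C@@]1(O[Si](CC)(CC)CC)C(C)=C | intermediate
21 | (2R,3R)-2-(2-acetoxypropan-2-yl)-3-[(5R)-2-methyl-3-oxo-5-(prop-1-en-2-yl)-5-(triethylsilyloxy)cyclopent-1-en-1-yl]-3-(triethylsilyloxy)propanoic acid | OC(=O)[C@@H](C(C)(C)OC(C)=O)[C@@H](O[Si](CC)(CC)CC)C1=C(C)C(=O)C[C@@]1(O[Si](CC)(CC)CC)C(C)=C | intermediate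
22 | Se-phenyl (2R,3R)-2-(2-acetoxypropan-2-yl)-3-[(5R)-2-methyl-3-oxo-5-(prop-1-en-2-yl)-5-(triethylsilyloxy)cyclopent-1-en-1-yl]-3-(triethylsilyloxy)propaneselenoate | O=C([Se]c1ccccc1)[C@@H](C(C)(C)OC(C)=O)[C@@H](O[Si](CC)(CC)CC)C2=C(C)C(=O)C[C@@]2(O[Si](CC)(CC)CC)C(C)=C | intermediate
23 | (1R,6R,7R,10S)-11-acetoxy-1,6-bis(triethylsilyloxy)guai-4-ene-3,8-dione | O=C1C[C@H](C)[C@]2(O[Si](CC)(CC)CC)CC(=O)C(C)=C2[C@H](O[Si](CC)(CC)CC)[C@@H]1C(C)(C)OC(C)=O | intermediate
24 | (1R,6R,7R,8R,10S)-11-acetoxy-8-hydroxy-1,6-bis(triethylsilyloxy)guai-4-en-3-one | O[C@@H]1C[C@H](C)[C@]2(O[Si](CC)(CC)CC)CC(=O)C(C)=C2[C@H](O[Si](CC)(CC)CC)[C@@H]1C(C)(C)OC(C)=O | intermediate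
25 | angelic acid, (Z)-2-methylbut-2-enoic acid | C/C=C(/C)C(=O)O | starting material
26 | angelic 2,4,6-trichlorobenzoic anhydride (not isolated) | C/C=C(/C)C(=O)OC(=O)c1c(Cl)cc(Cl)cc1Cl | intermediate
27 | (1R,6R,7R,8R,10S)-11-acetoxy-3-oxo-1,6-bis(triethylsilyloxy)guai-4-en-8-yl (Z)-2-methylbut-2-enoate | C/C=C(/C)C(=O)O[C@@H]1C[C@H](C)[C@]2(O[Si](CC)(CC)CC)CC(=O)C(C)=C2[C@H](O[Si](CC)(CC)CC)[C@@H]1C(C)(C)OC(C)=O | intermediate
28 | (1R,6R,7S,8R,10S)-11-acetoxy-1,6-dihydroxy-3-oxoguai-4-en-8-yl (Z)-2-methylbut-2-enoate | C/C=C(/C)C(=O)O[C@@H]1C[C@H](C)[C@]2(O)CC(=O)C(C)=C2[C@H](O)[C@@H]1C(C)(C)OC(C)=O | target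

## Step count and least certain steps

Total step count: 15. Longest linear sequence: 13 steps (steps 1–4 and 7–15, from 1); steps 5 and 6 form the side branch.

**Step 12 (key step).** The acyl radical may lose CO or be reduced to the aldehyde before it closes the ring, because the 7-endo addition has to compete with both. Hydrogen transfer to the planar C10 radical may also take place on the α face if the ring conformation exposes that face, which would give the C10 epimer. The fallback sets out from 23, obtained as any mixture of C10 epimers, and returns to 23, with C10 set by a directed hydrogenation instead of a radical hydrogen transfer. IBX in DMSO at 65 °C dehydrogenates C9–C10 and gives 11-acetoxy-1,6-bis(triethylsilyloxy)guaia-4,9-diene-3,8-dione F1. HF·pyridine frees both hydroxyls to give 11-acetoxy-1,6-dihydroxyguaia-4,9-diene-3,8-dione F2. Hydrogenation with [Ir(cod)(PCy3)(py)]PF6 in CH2Cl2 is directed by the allylic C1 hydroxyl and should deliver hydrogen to C10 on the face of that hydroxyl, giving (10S)-11-acetoxy-1,6-dihydroxyguai-4-ene-3,8-dione F3. TESOTf and 2,6-lutidine then restore 23.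

**Step 1.** The second equivalent of 2 may deprotonate the ring methylene of enolate 3 instead of adding to C1, or the magnesium enolate may aggregate and stay unreactive, so conversion may stall. The fallback sets out from 1 and returns at 4, building the carbinol by enolate chemistry. Wolff–Kishner removal of the C1 carbonyl (semicarbazide, then KOH, ethylene glycol, heat) gives 2-methylcyclopentane-1,3-dione F4. Ethanol and TsOH give 3-ethoxy-2-methylcyclopent-2-en-1-one F5. LiN(iPr)2 and then acetone give the aldol rac-3-ethoxy-5-(2-hydroxypropan-2-yl)-2-methylcyclopent-2-en-1-one F6. Mesylation and DBU elimination give 3-ethoxy-2-methyl-5-(propan-2-ylidene)cyclopent-2-en-1-one F7. NaN(SiMe3)2 followed by 2-(phenylsulfonyl)-3-phenyloxaziridine hydroxylates the dienolate at its α carbon and gives rac-3-ethoxy-5-hydroxy-2-methyl-5-(prop-1-en-2-yl)cyclopent-2-en-1-one F8. Dilute aqueous HCl hydrolyses the enol ether to 4.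

**Step 3.** Addition to the C5 carbonyl, which is flanked by the quaternary C1, may be slow for the bulky dithiane anion, which may instead remove a C2 proton or attack silicon of the enol ether. The fallback sets out from 5 and returns at 10, using a small primary carbanion at the alcohol oxidation level. [(4-Methoxybenzyl)oxy]methyllithium (from the tributylstannane and n-BuLi) is added to 5 and worked up with cold 1 M HCl, giving rac-3-{[(4-methoxybenzyl)oxy]methyl}-2-methyl-4-(prop-1-en-2-yl)-4-(triethylsilyloxy)cyclopent-2-en-1-one F9. DDQ in wet CH2Cl2 gives rac-3-(hydroxymethyl)-2-methyl-4-(prop-1-en-2-yl)-4-(triethylsilyloxy)cyclopent-2-en-1-one F10, and MnO2 oxidises this allylic alcohol to 10.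

**Step 7.** The new bond joins an enolate carbon that carries a quaternary centre to a formyl group flanked by a tetrasubstituted alkene and a quaternary carbon, so the addition may be slow. The magnesium enolate may also eliminate the β-silyloxy group at 23 °C, and facial control may erode for one of the two aldehyde enantiomers. The fallback sets out from 11 and 10 and returns at 18. It uses a small cyclic lithium enolate that cannot eliminate and sorts the stereoisomers afterwards. Benzenesulfonyl chloride in pyridine closes 11 to 4,4-dimethyloxetan-2-one F11. Its lithium enolate (LiN(iPr)2, THF, −78 °C) adds to 10 and gives 3-{hydroxy[2-methyl-3-oxo-5-(prop-1-en-2-yl)-5-(triethylsilyloxy)cyclopent-1-en-1-yl]methyl}-4,4-dimethyloxetan-2-one F12 as a stereoisomer mixture. TESCl and imidazole give its triethylsilyl ether F13. The lithium salt of 12 (n-BuLi, THF, −78 °C) opens the lactone at the acyl carbon, and 18 is separated from the diastereomeric imides by chromatography. This fallback gives up reagent control and costs material.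

**Step 14.** Acylation of the C8 hydroxyl next to the C7 side chain may be slow, and during heating the angeloyl group may isomerise to the tigloyl group or the acetyl group may move from O11 to O8. The fallback sets out from 24 and returns at 27, building the Z-enoate on the substrate. 2-[Bis(2,2,2-trifluoroethoxy)phosphoryl]propanoic acid is coupled to 24 (DCC, DMAP, CH2Cl2, 0 °C) to give the 8-O-{2-[bis(2,2,2-trifluoroethoxy)phosphoryl]propanoyl} ester F14. A Still–Gennari olefination (KN(SiMe3)2, 18-crown-6, THF, −78 °C, then acetaldehyde) then gives the Z-configured ester 27.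

## Further compounds

F1 | step 12 | (1R,6R,7R)-11-acetoxy-1,6-bis(triethylsilyloxy)guaia-4,9-diene-3,8-dione | O=C1C=C(C)[C@]2(O[Si](CC)(CC)CC)CC(=O)C(C)=C2[C@H](O[Si](CC)(CC)CC)[C@@H]1C(C)(C)OC(C)=O
F2 | step 12 | (1R,6R,7R)-11-acetoxy-1,6-dihydroxyguaia-4,9-diene-3,8-dione | O=C1C=C(C)[C@]2(O)CC(=O)C(C)=C2[C@H](O)[C@@H]1C(C)(C)OC(C)=O
F3 | step 12 | (1R,6R,7R,10S)-11-acetoxy-1,6-dihydroxyguai-4-ene-3,8-dione | O=C1C[C@H](C)[C@]2(O)CC(=O)C(C)=C2[C@H](O)[C@@H]1C(C)(C)OC(C)=O
F4 | step 1 | 2-methylcyclopentane-1,3-dione | CC1C(=O)CCC1=O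
F5 | step 1 | 3-ethoxy-2-methylcyclopent-2-en-1-one | CCOC1=C(C)C(=O)CC1
F6 | step 1 | rac-3-ethoxy-5-(2-hydroxypropan-2-yl)-2-methylcyclopent-2-en-1-one | CCOC1=C(C)C(=O)C(C(C)(C)O)C1
F7 | step 1 | 3-ethoxy-2-methyl-5-(propan-2-ylidene)cyclopent-2-en-1-one | CCOC1=C(C)C(=O)C(=C(C)C)C1
F8 | step 1 | rac-3-ethoxy-5-hydroxy-2-methyl-5-(prop-1-en-2-yl)cyclopent-2-en-1-one | CCOC1=C(C)C(=O)C(O)(C(C)=C)C1
F9 | step 3 | rac-3-{[(4-methoxybenzyl)oxy]methyl}-2-methyl-4-(prop-1-en-2-yl)-4-(triethylsilyloxy)cyclopent-2-en-1-one | CC1=C(COCc2ccc(OC)cc2)C(O[Si](CC)(CC)CC)(C(C)=C)CC1=O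
F10 | step 3 | rac-3-(hydroxymethyl)-2-methyl-4-(prop-1-en-2-yl)-4-(triethylsilyloxy)cyclopent-2-en-1-one | CC1=C(CO)C(O[Si](CC)(CC)CC)(C(C)=C)CC1=O
F11 | step 7 | 4,4-dimethyloxetan-2-one | CC1(C)CC(=O)O1
F12 | step 7 | 3-{hydroxy[2-methyl-3-oxo-5-(prop-1-en-2-yl)-5-(triethylsilyloxy)cyclopent-1-en-1-yl]methyl}-4,4-dimethyloxetan-2-one, stereoisomer mixture, drawn for the isomer that leads to 18 | O=C1OC(C)(C)[C@H]1[C@@H](O)C2=C(C)C(=O)C[C@@]2(O[Si](CC)(CC)CC)C(C)=C
F13 | step 7 | triethylsilyl ether of F12 at the carbinol oxygen, drawn for the isomer that leads to 18 | O=C1OC(C)(C)[C@H]1[C@@H](O[Si](CC)(CC)CC)C2=C(C)C(=O)C[C@@]2(O[Si](CC)(CC)CC)C(C)=C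
F14 | step 14 | (1R,6R,7R,8R,10S)-11-acetoxy-3-oxo-1,6-bis(triethylsilyloxy)guai-4-en-8-yl 2-[bis(2,2,2-trifluoroethoxy)phosphoryl]propanoate, epimer mixture at the phosphonate carbon | CC(C(=O)O[C@@H]1C[C@H](C)[C@]2(O[Si](CC)(CC)CC)CC(=O)C(C)=C2[C@H](O[Si](CC)(CC)CC)[C@@H]1C(C)(C)OC(C)=O)P(=O)(OCC(F)(F)F)OCC(F)(F)F
A1 | alternative 1 | oxygen-bridged hydroazulen-6-one with C3 dioxolane and C11 triethylsilyl ether | [C@@H]12C=C(C)[C@]3(O1)CC4(OCCO4)[C@@H](C)[C@@H]3C(=O)[C@@H]2C(C)(C)O[Si](CC)(CC)CC
A2 | alternative 2 | cis-fused hydroazulen-6-one with C1 and C3 benzyl ethers and C8 silyl ether | CC(C)(C)[Si](C)(C)O[C@@H]1C[C@H](C)[C@]2(OCc3ccccc3)C[C@@H](OCc4ccccc4)[C@H](C)[C@@H]2C(=O)C1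
A3 | alternative 3 | 6-O-(tert-butyldimethylsilyl) ether of 28 | C/C=C(/C)C(=O)O[C@@H]1C[C@H](C)[C@]2(O)CC(=O)C(C)=C2[C@H](O[Si](C)(C)C(C)(C)C)[C@@H]1C(C)(C)OC(C)=O
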